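**Strategy.** Everything rests on opening pyranone ring E at the C3′–C4′ bond. The tertiary carbinol C3′, which ring E shares with furanone ring D, and the neighbouring aryl ketone C4′ on benzo ring F form an acyloin, so the bond is traced back to an aryl aldehyde and a C3′ ketone. One carbene-catalysed crossed benzoin reaction should then form C3′–C4′, close ring E and set C3′. Its precursor 22 is the ring-A dienone bearing the ring-D furanone ketone and, on the oxygen of quaternary C8, a 2-formyl-3,5-bis(methoxymethoxy)phenyl group; it is built from an afzelechin-derived 5,8-quinone by alkenyllithium addition, O-arylation, dihydroxylation and oxidation.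

Key step: step 15

Remark: rings A and C keep flavan numbering (C2–C8a); the new part is numbered C2′ (ArCH–O), C3′ and C4′, with ring D the furanone, ring E the pyranone and ring F its benzo ring; in this numbering the target is (2R,3S,8R,2′R,3′S).
Remark: the C3 hydroxyl is carried as a silyl ether, because a free secondary hydroxyl would compete with the C8 alkoxide in the O-arylation and with C3′–OH in the oxidation.
Remark: nothing near C8 controls the face of the quinone addition in step 8; the two C8 epimers are assumed to be separable by chromatography.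

**Step 1**
Reactants: 1 (+)-afzelechin
Product: 2 (2R,3S)-5,7-bis(methoxymethoxy)-2-[4-(methoxymethoxy)phenyl]chroman-3-ol
Conditions: MOMCl (3.3 equiv), K2CO3, acetone, 0 °C to rt
Reagents that add atoms: chloromethyl methyl ether, COCCl
Why: Williamson O-alkylation of the three phenoxides, while K2CO3 does not ionise the secondary C3 alcohol, which stays free; no stereocentre is involved.

**Step 2**
Reactants: 2 (2R,3S)-5,7-bis(methoxymethoxy)-2-[4-(methoxymethoxy)phenyl]chroman-3-ol
Product: 3 3-O-tert-butyldimethylsilyl ether of 2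
Conditions: TBSCl, imidazole, DMF, rt
Reagents that add atoms: tert-butyldimethylsilyl chloride, CC(C)(C)[Si](C)(C)Cl
Why: Silylation of the only remaining hydroxyl, giving a group that withstands organolithiums, oxidants and base and falls with the acetals in the final acid step.

**Step 3**
Reactants: 3 3-O-tert-butyldimethylsilyl ether of 2
Product: 4 8-bromo derivative of 3
Conditions: NBS, CH2Cl2, −78 °C to 0 °C
Reagents that add atoms: N-bromosuccinimide, O=C1CCC(=O)N1Br
Why: Electrophilic aromatic bromination of the phloroglucinol-type ring A, which in 5,7-di-O-alkyl flavan-3-ol ethers goes to C8 (next to the ring oxygen and less hindered than C6 between two alkoxy groups), ring B being far less activated.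

**Step 4**
Reactants: 4 8-bromo derivative of 3
Product: 7 8-hydroxy derivative of 3, via aryllithium 5 (not isolated), via lithium aryl(trimethoxy)borate 6 (not isolated)
Conditions: n-BuLi, THF, −78 °C; B(OMe)3, −78 °C to 0 °C; then AcOH, H2O2 (30 % aq.), 0 °C
Reagents that add atoms: hydrogen peroxide, OO
Why: Bromine–lithium exchange, borylation and oxidation of the C–B bond with 1,2-migration of the aryl group to oxygen should turn the C8 bromide into the C8 phenol, para to the C5 ether.

**Step 5**
Reactants: 7 8-hydroxy derivative of 3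
Product: 8 (2R,3S)-3-(tert-butyldimethylsilyloxy)-7-(methoxymethoxy)-2-[4-(methoxymethoxy)phenyl]-3,4-dihydro-2H-chromene-5,8-dione
Conditions: PhI(OAc)2, MeCN–H2O (3:1), 0 °C
Reagents that add atoms: water, O
Why: Oxidative dealkylation of a para-alkoxyphenol by the hypervalent iodine reagent, in which water adds at C5 of the phenoxonium ion and the hemiketal loses methoxymethanol, should give the para-quinone and so turn exactly the C5 oxygen into the later ring-A carbonyl.

**Step 6**
Reactants: 9 4-hydroxybenzaldehyde
Product: 10 4-(methoxymethoxy)benzaldehyde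
Conditions: MOMCl, i-Pr2NEt, CH2Cl2, 0 °C to rt
Reagents that add atoms: chloromethyl methyl ether, COCCl
Why: O-Alkylation of the phenol, so that the later organolithium meets no acidic proton.

**Step 7**
Reactants: 10 4-(methoxymethoxy)benzaldehyde
Product: 11 (E)-1-(2-iodovinyl)-4-(methoxymethoxy)benzene
Conditions: CHI3, CrCl2, THF, 0 °C to rt
Reagents that add atoms: iodoform, IC(I)I
Why: Takai olefination, in which anti elimination from the gem-dichromium adduct gives the E-alkenyl iodide.

**Step 8**
Reactants: 11 (E)-1-(2-iodovinyl)-4-(methoxymethoxy)benzene; 8 (2R,3S)-3-(tert-butyldimethylsilyloxy)-7-(methoxymethoxy)-2-[4-(methoxymethoxy)phenyl]-3,4-dihydro-2H-chromene-5,8-dione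
Product: 13 (2R,3S,8R)-3-(tert-butyldimethylsilyloxy)-8-hydroxy-7-(methoxymethoxy)-2-[4-(methoxymethoxy)phenyl]-8-[(E)-2-[4-(methoxymethoxy)phenyl]ethenyl]-3,4-dihydro-2H-chromen-5(8H)-one, via alkenyllithium 12 (not isolated)
Conditions: 11, t-BuLi (2.0 equiv), Et2O, −78 °C; then 8, THF, −78 °C; H2O; separation of the C8 epimers on Et3N-buffered SiO2
Reagents that add atoms: none
Why: Iodine–lithium exchange with retention of alkene geometry, then 1,2-addition to the C8 carbonyl, which lies between the two oxygen-bearing carbons and can chelate lithium with the acetal oxygen, whereas the C5 carbonyl is deactivated as a doubly vinylogous ester; the remote C2/C3 centres give no useful facial bias, so both C8 epimers are expected in comparable amounts and the (8R) epimer (C8–OH on the ring-A face opposite to the C2 aryl group) is secured by the separation.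

**Step 9**
Reactants: 14 1-fluoro-3,5-dimethoxybenzene
Product: 16 2-fluoro-4,6-dimethoxybenzaldehyde, via iminium salt 15 (not isolated)
Conditions: POCl3, DMF, 0 °C to 70 °C; then H2O
Reagents that add atoms: N,N-dimethylformamide, CN(C)C=O; water, O
Why: Vilsmeier–Haack formylation para to one methoxy group and ortho to the other, next to fluorine, the position between the two methoxy groups being more hindered.

**Step 10**
Reactants: 16 2-fluoro-4,6-dimethoxybenzaldehyde
Product: 17 2-fluoro-4,6-dihydroxybenzaldehyde
Conditions: BBr3, CH2Cl2, −78 °C to rt; then H2O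
Reagents that add atoms: none
Why: Lewis-acid cleavage of both aryl methyl ethers, which leaves the aldehyde and the C–F bond untouched.

**Step 11**
Reactants: 17 2-fluoro-4,6-dihydroxybenzaldehyde
Product: 18 2-fluoro-4,6-bis(methoxymethoxy)benzaldehyde
Conditions: MOMCl (3 equiv), i-Pr2NEt, CH2Cl2, 0 °C to 40 °C
Reagents that add atoms: chloromethyl methyl ether, COCCl
Why: Double O-alkylation gives acetal ethers that survive the later basic, oxidative and carbene steps and fall with mild acid at the end.

**Step 12**
Reactants: 13 (8R)-quinol from step 8; 18 2-fluoro-4,6-bis(methoxymethoxy)benzaldehyde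
Product: 19 8-O-[2-formyl-3,5-bis(methoxymethoxy)phenyl] ether of 13
Conditions: NaH (1.2 equiv), THF–DMF (1:4), 0 °C; then 18 (1.5 equiv), 0 °C to rt
Reagents that add atoms: none
Why: Nucleophilic aromatic substitution (addition–elimination) of the fluoride ortho to the formyl group by the tertiary alkoxide; the C3 oxygen is blocked, the aldehyde has no α-hydrogen, and C8 keeps its configuration because only its O–H bond reacts.

**Step 13**
Reactants: 19 8-O-[2-formyl-3,5-bis(methoxymethoxy)phenyl] ether of 13
Product: 21 (2R,3S,8R,2′R,3′S) ring-D alcohol with the dihydrofuran fused at C7–C8, via diol 20 (not isolated)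
Conditions: OsO4 (5 mol %), NMO, acetone–H2O (5:1), rt; then PPTS (20 mol %), CH2Cl2, 35 °C
Reagents that add atoms: osmium tetroxide, O=[Os](=O)(=O)=O; N-methylmorpholine N-oxide, C[N+]1([O-])CCOCC1; water, O
Why: Upjohn syn-dihydroxylation of the electron-rich styrene (the push–pull enol ethers of ring A react far more slowly with OsO4), then acid-catalysed alkoxy exchange at the β-carbon C7 of the vinylogous ester, where the benzylic C2′ hydroxyl adds 5-exo-trig and methoxymethanol leaves, closing ring D; either alkene face may react, which is immaterial because C3′ becomes a ketone in step 14 and C2′ is equilibrated in step 15 (the isomer drawn has 2′-aryl and 3′-OH cis, as follows from syn addition to the E-alkene).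

**Step 14**
Reactants: 21 ring-D alcohol
Product: 22 (2R,3S,8R,2′R) furanone aldehyde with C3′ as ketone and the C8 aryloxy group intact (key-step precursor)
Conditions: Dess–Martin periodinane, CH2Cl2, 0 °C to rt
Reagents that add atoms: none
Why: Dess–Martin oxidation of the only secondary carbinol under near-neutral conditions that should neither fragment the dienone nor touch C8; the 2′-epimer that arises from the other alkene face is carried along.

**Step 15**
Reactants: 22 furanone aldehyde (ring E open)
Product: 23 (2R,3S,8R,2′R,3′S) pentacyclic acyloin: genkwanol C with its four phenols as methoxymethyl ethers and C3–OH as tert-butyldimethylsilyl ether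
Conditions: 2-(pentafluorophenyl)-6,7-dihydro-5H-pyrrolo[2,1-c][1,2,4]triazol-2-ium tetrafluoroborate (20 mol %), DBU (20 mol %), THF, rt to 40 °C
Reagents that add atoms: none
Why: The carbene set free from the triazolium salt adds to the aldehyde, proton transfer gives the Breslow enaminol, its nucleophilic carbon attacks the C3′ ketone, and a second proton transfer with loss of the carbene releases the α-hydroxy ketone. The closest known reaction type is the carbene-catalysed intramolecular crossed aldehyde–ketone benzoin cyclisation of 2-(2-oxoalkoxy)benzaldehydes to 3-hydroxychroman-4-ones. Ring E is closed in the 6-exo-trig mode. The new centre C3′ is fixed by the short C8–O–aryl tether, which can deliver the acyl carbon only to the face of ring D that carries the C8–O bond, so the D/E fusion is cis and the hydroxyl ends up on the other face. C2′, an α-keto benzylic ether centre, should epimerise through its enol under DBU, and the epimer whose aryl group lies anti to the incoming acyl carbon cyclises faster, so both 2′-epimers of 22 should converge on the (2′R,3′S) product. The step needs the aldehyde to act only as donor and the ketone only as acceptor, which is secured because the aldehyde cannot enolise and is too hindered to self-condense, while the ketone is activated by the inductive pull of the oxygen substituents on both α-carbons and is held next to the aldehyde.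

**Step 16**
Reactants: 23 protected genkwanol C
Product: 24 genkwanol C
Conditions: HCl (2 M aq.), MeOH–THF (1:1), rt to 35 °C
Reagents that add atoms: none
Why: Acid-catalysed solvolysis of the four aryl acetals and the silyl ether frees the phenols and the C3 alcohol without touching a stereocentre; mild conditions are chosen because the benzylic C2–O and C2′–O bonds could ionise under forcing acid.

**Compound list**

1 | (+)-afzelechin, (2R,3S)-2-(4-hydroxyphenyl)chromane-3,5,7-triol | Oc1cc(O)c2C[C@H](O)[C@@H](c3ccc(O)cc3)Oc2c1 | starting material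
2 | (2R,3S)-5,7-bis(methoxymethoxy)-2-[4-(methoxymethoxy)phenyl]chroman-3-ol | COCOc1cc(OCOC)c2C[C@H](O)[C@@H](c3ccc(OCOC)cc3)Oc2c1 | intermediate
3 | 3-O-tert-butyldimethylsilyl ether of 2 | COCOc1cc(OCOC)c2C[C@H](O[Si](C)(C)C(C)(C)C)[C@@H](c3ccc(OCOC)cc3)Oc2c1 | intermediate
4 | 8-bromo derivative of 3 | COCOc1cc(OCOC)c2C[C@H](O[Si](C)(C)C(C)(C)C)[C@@H](c3ccc(OCOC)cc3)Oc2c1Br | intermediate
5 | 8-lithio derivative of 3 (aryllithium, not isolated) | COCOc1cc(OCOC)c2C[C@H](O[Si](C)(C)C(C)(C)C)[C@@H](c3ccc(OCOC)cc3)Oc2c1[Li] | intermediate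
6 | lithium aryl(trimethoxy)borate, boron on C8 (not isolated) | [Li+].COCOc1cc(OCOC)c2C[C@H](O[Si](C)(C)C(C)(C)C)[C@@H](c3ccc(OCOC)cc3)Oc2c1[B-](OC)(OC)OC | intermediate
7 | 8-hydroxy derivative of 3 (phenol para to the C5 ether) | COCOc1cc(OCOC)c2C[C@H](O[Si](C)(C)C(C)(C)C)[C@@H](c3ccc(OCOC)cc3)Oc2c1O | intermediate
8 | (2R,3S)-3-(tert-butyldimethylsilyloxy)-7-(methoxymethoxy)-2-[4-(methoxymethoxy)phenyl]-3,4-dihydro-2H-chromene-5,8-dione | O=C1C=C(OCOC)C(=O)C2=C1C[C@H](O[Si](C)(C)C(C)(C)C)[C@@H](c1ccc(OCOC)cc1)O2 | intermediate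
9 | 4-hydroxybenzaldehyde | O=Cc1ccc(O)cc1 | starting material
10 | 4-(methoxymethoxy)benzaldehyde | COCOc1ccc(C=O)cc1 | intermediate
11 | (E)-1-(2-iodovinyl)-4-(methoxymethoxy)benzene | COCOc1ccc(/C=C/I)cc1 | intermediate
12 | (E)-2-[4-(methoxymethoxy)phenyl]vinyllithium (not isolated) | COCOc1ccc(/C=C/[Li])cc1 | intermediate
13 | (2R,3S,8R)-quinol: 8-hydroxy-8-[(E)-4-(methoxymethoxy)styryl] dienone, C8–OH anti to the C2 aryl group | O=C1C=C(OCOC)[C@](O)(/C=C/c3ccc(OCOC)cc3)C2=C1C[C@H](O[Si](C)(C)C(C)(C)C)[C@@H](c1ccc(OCOC)cc1)O2 | intermediate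
14 | 1-fluoro-3,5-dimethoxybenzene | COc1cc(F)cc(OC)c1 | starting material
15 | N-(2-fluoro-4,6-dimethoxybenzylidene)-N-methylmethanaminium dichlorophosphate (not isolated) | C[N+](C)=Cc1c(F)cc(OC)cc1OC.[O-]P(=O)(Cl)Cl | intermediate
16 | 2-fluoro-4,6-dimethoxybenzaldehyde | COc1cc(F)c(C=O)c(OC)c1 | intermediate
17 | 2-fluoro-4,6-dihydroxybenzaldehyde | Oc1cc(F)c(C=O)c(O)c1 | intermediate
18 | 2-fluoro-4,6-bis(methoxymethoxy)benzaldehyde | COCOc1cc(F)c(C=O)c(OCOC)c1 | intermediate
19 | (2R,3S,8R) 8-O-[2-formyl-3,5-bis(methoxymethoxy)phenyl] ether of 13 | O=C1C=C(OCOC)[C@](Oc3cc(OCOC)cc(OCOC)c3C=O)(/C=C/c3ccc(OCOC)cc3)C2=C1C[C@H](O[Si](C)(C)C(C)(C)C)[C@@H](c1ccc(OCOC)cc1)O2 | intermediate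
20 | (2R,3S,8R,2′R,3′S) diol: styryl group of 19 replaced by C3′H(OH)–C2′H(OH)Ar, formed with its alkene-face isomer (not isolated) | O=C1C=C(OCOC)[C@](Oc3cc(OCOC)cc(OCOC)c3C=O)([C@@H](O)[C@H](O)c3ccc(OCOC)cc3)C2=C1C[C@H](O[Si](C)(C)C(C)(C)C)[C@@H](c1ccc(OCOC)cc1)O2 | intermediate
21 | (2R,3S,8R,2′R,3′S) ring-D alcohol: dihydrofuran O–C2′H(Ar)–C3′H(OH) fused at C7–C8, aryl and hydroxyl cis and anti to the C8 aryloxy group; formed with its face isomer | O=C1C=C2O[C@H](c3ccc(OCOC)cc3)[C@H](O)[C@]2(Oc3cc(OCOC)cc(OCOC)c3C=O)C2=C1C[C@H](O[Si](C)(C)C(C)(C)C)[C@@H](c1ccc(OCOC)cc1)O2 | intermediate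
22 | (2R,3S,8R,2′R) C8-aryloxy furanone aldehyde, ring E open (key-step precursor; with its 2′-epimer) | O=C1C=C2O[C@H](c3ccc(OCOC)cc3)C(=O)[C@]2(Oc3cc(OCOC)cc(OCOC)c3C=O)C2=C1C[C@H](O[Si](C)(C)C(C)(C)C)[C@@H](c1ccc(OCOC)cc1)O2 | intermediate
23 | (2R,3S,8R,2′R,3′S) genkwanol C tetrakis(methoxymethyl) ether 3-O-tert-butyldimethylsilyl ether | O=C1C=C2O[C@H](c3ccc(OCOC)cc3)[C@@]3(O)C(=O)c4c(OCOC)cc(OCOC)cc4O[C@@]23C2=C1C[C@H](O[Si](C)(C)C(C)(C)C)[C@@H](c1ccc(OCOC)cc1)O2 | intermediate
24 | genkwanol C | O=C1C=C2O[C@H](c3ccc(O)cc3)[C@@]3(O)C(=O)c4c(O)cc(O)cc4O[C@@]23C2=C1C[C@H](O)[C@@H](c1ccc(O)cc1)O2 | target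

**Totals.** Total step count: 16. Longest linear sequence: 11 steps (steps 1–5, 8, 12–16, from afzelechin 1).

**Steps most likely to fail**

Step 15. The carbene may fail to add to an aldehyde that is flanked by two ortho oxygen substituents and deactivated by three donors. Alternatively, the C3′ alkoxide formed on addition may fragment towards an aromatic ring A before the catalyst is released. The fallback makes the same bond reductively. It sets out from 22: SmI2 in THF–t-BuOH at −78 °C should couple aldehyde and ketone in an intramolecular pinacol cyclisation to the ring-E cis-diol, the 4′-hydroxy-4′-deoxo analogue of 23 F1. IBX in DMSO at rt should then oxidise its secondary benzylic carbinol, and the fallback comes back to the route at 23.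

Step 12. Substitution by the hindered tertiary alkoxide may be too slow, so that reversible addition to the aldehyde and base-induced decomposition of the dienone take over. The fallback arylates a slimmer, more acidic propargylic carbinol instead. It sets out from quinone 8, with aldehyde 10 as source of the alkyne. Aldehyde 10 with dimethyl (1-diazo-2-oxopropyl)phosphonate and K2CO3 in MeOH should give 1-ethynyl-4-(methoxymethoxy)benzene F2. Its lithium acetylide (n-BuLi, THF, −78 °C) should add to C8 of 8 to give the (8R)-alkynyl quinol F3, after the same separation of C8 epimers as for 13. NaH and 18 in THF–DMF should give the alkynyl aryl ether F4. H2 over Pd on CaCO3 poisoned with Pb(OAc)2, with quinoline, should give the Z-alkene isomer of 19 F5. The conditions of step 13 should then lead through the erythro diol F6 to the 2′,3′-trans ring-D alcohol F7, and the conditions of step 14 bring the fallback back to the route at ketone 22.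

Step 8. Electron transfer from the organolithium may reduce the quinone, some attack may occur at the C5 carbonyl, and the addition has no facial preference. The fallback removes the redox and regiochemical risks by masking C5; the epimer separation stays. It sets out from phenol 7: PhI(OAc)2 in MeOH should give the mixed quinone monoketal 5-methoxy-5-(methoxymethoxy) dienone F8 (either configuration at C5), in which C8 is the only carbonyl. Alkenyllithium 12 should add to it to give the quinol ketal F9. Oxalic acid on wet SiO2 in CH2Cl2 should hydrolyse the ketal, and the fallback comes back to the route at quinol 13.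

**Further compounds**

F1 | step 15 | (2R,3S,8R,2′R,3′S) ring-E cis-diol, 4′-hydroxy-4′-deoxo analogue of 23 | O=C1C=C2O[C@H](c3ccc(OCOC)cc3)[C@@]3(O)[C@H](O)c4c(OCOC)cc(OCOC)cc4O[C@@]23C2=C1C[C@H](O[Si](C)(C)C(C)(C)C)[C@@H](c1ccc(OCOC)cc1)O2
F2 | step 12 | 1-ethynyl-4-(methoxymethoxy)benzene | C#Cc1ccc(OCOC)cc1
F3 | step 12 | (2R,3S,8R)-8-hydroxy-8-{[4-(methoxymethoxy)phenyl]ethynyl} quinol | O=C1C=C(OCOC)[C@](O)(C#Cc3ccc(OCOC)cc3)C2=C1C[C@H](O[Si](C)(C)C(C)(C)C)[C@@H](c1ccc(OCOC)cc1)O2
F4 | step 12 | 8-O-[2-formyl-3,5-bis(methoxymethoxy)phenyl] ether of F3 | O=C1C=C(OCOC)[C@](Oc3cc(OCOC)cc(OCOC)c3C=O)(C#Cc3ccc(OCOC)cc3)C2=C1C[C@H](O[Si](C)(C)C(C)(C)C)[C@@H](c1ccc(OCOC)cc1)O2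
F5 | step 12 | Z-alkene isomer of 19 | O=C1C=C(OCOC)[C@](Oc3cc(OCOC)cc(OCOC)c3C=O)(/C=C\c3ccc(OCOC)cc3)C2=C1C[C@H](O[Si](C)(C)C(C)(C)C)[C@@H](c1ccc(OCOC)cc1)O2
F6 | step 12 | (2′R,3′R) erythro diol from F5, with its face isomer | O=C1C=C(OCOC)[C@](Oc3cc(OCOC)cc(OCOC)c3C=O)([C@H](O)[C@H](O)c3ccc(OCOC)cc3)C2=C1C[C@H](O[Si](C)(C)C(C)(C)C)[C@@H](c1ccc(OCOC)cc1)O2
F7 | step 12 | (2′R,3′R) ring-D alcohol, 2′-aryl and 3′-hydroxyl trans (3′-epimer of 21) | O=C1C=C2O[C@H](c3ccc(OCOC)cc3)[C@@H](O)[C@]2(Oc3cc(OCOC)cc(OCOC)c3C=O)C2=C1C[C@H](O[Si](C)(C)C(C)(C)C)[C@@H](c1ccc(OCOC)cc1)O2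
F8 | step 8 | (2R,3S)-5-methoxy-5,7-bis(methoxymethoxy) quinone monoketal, C8 ketone, either configuration at C5 | COCOC1(OC)C=C(OCOC)C(=O)C2=C1C[C@H](O[Si](C)(C)C(C)(C)C)[C@@H](c1ccc(OCOC)cc1)O2
F9 | step 8 | (8R)-quinol ketal: C5 mixed ketal of 13 | COCOC1(OC)C=C(OCOC)[C@](O)(/C=C/c3ccc(OCOC)cc3)C2=C1C[C@H](O[Si](C)(C)C(C)(C)C)[C@@H](c1ccc(OCOC)cc1)O2
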